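**Assumption:** the SMILES is taken as the absolute configuration (1S,3R,5R,6S,7R,9S,11S,12S; trans-fused hydroazulene). Locants C1–C20 in descriptive text follow dictyotane numbering: ring C1–C10, C18 on C10, C19 on C4, side chain C11(C17)–C12–C13–C14=C15(C16)(C20).

## Retrosynthetic overview

1. Target ⇐ prenyl terminus by cross-metathesis of an allyl group; C3–OH and C9–OH by double allylic hydroxylation of the two exocyclic methylenes.
2. trans-Hydroazulene core ⇐ transannular C1–C5 bond formation in a ten-membered 1(10)E-ene / 4(19)-ene / 5,6-trans-epoxide (vinyl-epoxide-triggered cation–olefin closure).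
3. Ten-membered ring ⇐ C5–C6 bond and epoxide made together by a macrocyclising sulfur-ylide epoxidation of a lactol (masked C6 aldehyde) carrying an allylic bromide.
4. All-cis C7/C11/C12 array ⇐ butenolide from a propargylic alcohol (carbomagnesiation/CO2), reduced from the face opposite the allyl group; C12 from asymmetric allylation.
5. Chain ⇐ geranyl acetate (C1, C2, C7–C10, C18) + methallyl alcohol (C3–C5, C19). Ring order: ten-membered carbocycle first, then the five- and seven-membered rings together by the one transannular bond.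

## Route

Step 1
Reactants: 1 geranyl acetate
Product: 3 (2E)-3-methyl-6-oxohex-2-en-1-yl acetate, via ozonide 2 (not isolated)
Conditions: O3, CH2Cl2, pyridine (cat.), −78 °C; then Me2S, −78 → 23 °C
Reagents that add atoms: ozone, [O-][O+]=O
Why: Chemoselective ozonolysis with reductive work-up cleaves only the electron-rich terminal alkene because the 2,3-alkene is deactivated by its allylic acetate, so the E-configured future C1=C10 alkene is carried through intact.

Step 2
Reactants: 3 (2E)-3-methyl-6-oxohex-2-en-1-yl acetate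
Product: 5 (2E)-3-methylhept-2-en-6-yn-1-ol, via alkynyl acetate 4 (not isolated)
Conditions: dimethyl (1-diazo-2-oxopropyl)phosphonate, K2CO3 (3 equiv), MeOH, 0 → 23 °C
Reagents that add atoms: dimethyl (1-diazo-2-oxopropyl)phosphonate, COP(=O)(OC)C(=[N+]=[N-])C(C)=O
Why: The Ohira–Bestmann variant of the Seyferth–Gilbert homologation turns the aldehyde into the terminal alkyne (future C7≡C11) under K2CO3/MeOH, which also methanolyses the allylic acetate in the same flask.

Step 3
Reactants: 5 (2E)-3-methylhept-2-en-6-yn-1-ol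
Product: 6 (2E)-1-bromo-3-methylhept-2-en-6-yne
Conditions: CBr4, PPh3, CH2Cl2, −20 °C
Reagents that add atoms: tetrabromomethane, BrC(Br)(Br)Br
Why: Appel bromination converts the primary allylic alcohol into the bromide by SN2 at low temperature without allylic transposition or loss of the E geometry.

Step 4
Reactants: 6 (2E)-1-bromo-3-methylhept-2-en-6-yne; 7 2-methylprop-2-en-1-ol
Product: 9 (5E)-6-methyl-2-methylidenedec-5-en-9-yn-1-ol, via dilithio dianion 8 (not isolated)
Conditions: 7 (3 equiv), n-BuLi (6 equiv), TMEDA, Et2O, 0 → 23 °C; then 6, THF, −78 → 0 °C; then H2O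
Reagents that add atoms: none
Why: The C,O-dianion of methallyl alcohol is alkylated at its carbanion terminus by the primary allylic bromide in an SN2 reaction, adding C3–C5 and C19 with the 1,1-disubstituted alkene already in place, the excess dianion absorbing the acidic alkyne proton.

Step 5
Reactants: 9 (5E)-6-methyl-2-methylidenedec-5-en-9-yn-1-ol
Product: 11 (6E)-11-hydroxy-6-methyl-10-methylideneundec-6-en-2-ynal, via dilithio alkoxide acetylide 10 (not isolated)
Conditions: n-BuLi (2.2 equiv), THF, −78 °C; then DMF, −78 → 0 °C; then inverse quench into aq. KH2PO4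
Reagents that add atoms: N,N-dimethylformamide, CN(C)C=O
Why: Formylation of the lithium acetylide with DMF and an inverse phosphate quench gives the ynal (C12) directly from the unprotected alkynol.

Step 6
Reactants: 11 (6E)-11-hydroxy-6-methyl-10-methylideneundec-6-en-2-ynal
Product: 13 (4S,9E)-9-methyl-13-methylidenetetradeca-1,9-dien-5-yne-4,14-diol, via borinate 12 (not isolated)
Conditions: (−)-B-allyldiisopinocampheylborane (from (+)-α-pinene, 1.6 equiv), Et2O, −78 °C; then NaOH, H2O2, 0 → 23 °C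
Reagents that add atoms: (−)-B-allyldiisopinocampheylborane, C=CCB([C@@H]1C[C@@H]2C[C@H]([C@H]1C)C2(C)C)[C@@H]1C[C@@H]2C[C@H]([C@H]1C)C2(C)C
Why: Brown asymmetric allylboration through a chair transition state on the Si face of the ynal (the sense that gives (S)-1-phenylbut-3-en-1-ol from benzaldehyde) sets C12 as S, the only reagent-controlled stereocentre of the route.

Step 7
Reactants: 13 (4S,9E)-9-methyl-13-methylidenetetradeca-1,9-dien-5-yne-4,14-diol
Product: 16 (5S)-3-[(3E)-8-hydroxy-3-methyl-7-methylideneoct-3-en-1-yl]-4-methyl-5-(prop-2-en-1-yl)furan-2(5H)-one, via alkenylmagnesium chelate 14 (not isolated), via hydroxy acid 15 (not isolated)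
Conditions: MeMgBr (5 equiv), CuI (0.2 equiv), THF, 0 → 23 °C; then CO2 (1 atm), 0 °C; then 2 M HCl
Reagents that add atoms: methylmagnesium bromide, C[Mg]Br; carbon dioxide, O=C=O
Why: Duboudin copper-catalysed anti-carbomagnesiation of the propargylic alkoxide puts methyl (C17) on C11 and a chelated magnesium on C7, whose carboxylation and acid-induced lactonisation give the butenolide with C6 installed regiospecifically.

Step 8
Reactants: 16 (5S)-3-[(3E)-8-hydroxy-3-methyl-7-methylideneoct-3-en-1-yl]-4-methyl-5-(prop-2-en-1-yl)furan-2(5H)-one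
Product: 17 (3R,4S,5S)-3-[(3E)-8-hydroxy-3-methyl-7-methylideneoct-3-en-1-yl]-4-methyl-5-(prop-2-en-1-yl)oxolan-2-one
Conditions: Cu(OAc)2 (5 mol%), 1,2-bis(diphenylphosphino)benzene (5 mol%), (EtO)2MeSiH (2 equiv), t-BuOH (2 equiv), toluene, 23 °C
Reagents that add atoms: none
Why: Copper hydride conjugate reduction (Stryker–Lipshutz type) delivers hydride to C11 and then a proton to C7 on the face opposite the C12 allyl group, giving the all-cis lactone (C11 S, C7 R) while isolated alkenes are untouched.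

Step 9
Reactants: 17 (3R,4S,5S)-3-[(3E)-8-hydroxy-3-methyl-7-methylideneoct-3-en-1-yl]-4-methyl-5-(prop-2-en-1-yl)oxolan-2-one
Product: 18 (3R,4S,5S)-3-[(3E)-7-(bromomethyl)-3-methylocta-3,7-dien-1-yl]-4-methyl-5-(prop-2-en-1-yl)oxolan-2-one
Conditions: CBr4, PPh3, CH2Cl2, −20 °C
Reagents that add atoms: tetrabromomethane, BrC(Br)(Br)Br
Why: Appel bromination of the 2-substituted allylic alcohol gives the allylic bromide (both allyl termini are CH2, so no regiochemical issue) without touching the lactone.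

Step 10
Reactants: 18 (3R,4S,5S)-3-[(3E)-7-(bromomethyl)-3-methylocta-3,7-dien-1-yl]-4-methyl-5-(prop-2-en-1-yl)oxolan-2-one
Product: 19 (3R,4S,5S)-3-[(3E)-7-(bromomethyl)-3-methylocta-3,7-dien-1-yl]-4-methyl-5-(prop-2-en-1-yl)oxolan-2-ol (anomer mixture)
Conditions: i-Bu2AlH (1.1 equiv), CH2Cl2, −78 °C; aq. potassium sodium tartrate
Reagents that add atoms: none
Why: Partial reduction of the γ-lactone with i-Bu2AlH at −78 °C stops at the lactol via the stable aluminium hemiacetal, unveiling C6 at the aldehyde oxidation level without epimerising C7.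

Step 11
Reactants: 19 (3R,4S,5S)-3-[(3E)-7-(bromomethyl)-3-methylocta-3,7-dien-1-yl]-4-methyl-5-(prop-2-en-1-yl)oxolan-2-ol
Product: 22 (2S,3S)-2-[(1S,2R,5E,10S)-5-methyl-9-methylidene-11-oxabicyclo[8.1.0]undec-5-en-2-yl]hex-5-en-3-yl acetate, via thiolanium bromide 20 (not isolated), via epoxy alkoxide 21 (not isolated)
Conditions: tetrahydrothiophene (5 equiv), acetone, 23 °C; then LiN(SiMe3)2 (2.3 equiv), THF (0.002 M), −78 → −40 °C; then Ac2O, DMAP, −40 → 0 °C
Reagents that add atoms: acetic anhydride, CC(=O)OC(C)=O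
Why: Proposed new method: a Corey–Chaykovsky epoxidation run as a macrocyclisation, in which the S-allyl thiolanium ylide adds to the aldehyde tautomer of the lithium lactolate in the Felkin–Anh sense (largest group C11 anti, giving C6 S) and the anti betaine closes irreversibly to the trans vinyl epoxide (C5 S) so that the ten-membered ring is formed, after which the freed C12 alkoxide is acetylated in the same flask; the closest known reactions are intermolecular epoxidations of aldehydes with allyl sulfonium ylides and Wittig olefinations of lactols.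

Step 12
Reactants: 22 (2S,3S)-2-[(1S,2R,5E,10S)-5-methyl-9-methylidene-11-oxabicyclo[8.1.0]undec-5-en-2-yl]hex-5-en-3-yl acetate
Product: 23 (2S,3S)-2-[(3aR,4S,5R,8aS)-4-hydroxy-3,8-dimethylidenedecahydroazulen-5-yl]hex-5-en-3-yl acetate
Conditions: BF3·OEt2 (0.2 equiv), 2,6-di-tert-butyl-4-methylpyridine (0.3 equiv), CH2Cl2, −78 → −40 °C
Reagents that add atoms: none
Why: Lewis-acid-catalysed transannular epoxide–olefin cyclisation of the type known for parthenolide to micheliolide, in which C1 of the 1(10)E alkene opens the allylic C5–O bond with inversion (C5 R, anti to the retained C6 hydroxyl) through the fold that staggers C10 against H5 rather than C6 (trans ring fusion, C1 S) and the C10 cation loses a C18 proton to the hindered base to give the exocyclic alkene.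

Step 13
Reactants: 23 (2S,3S)-2-[(3aR,4S,5R,8aS)-4-hydroxy-3,8-dimethylidenedecahydroazulen-5-yl]hex-5-en-3-yl acetate
Product: 24 (2S,3S)-2-[(2R,3aR,4S,5R,7S,8aS)-2,4,7-trihydroxy-3,8-dimethylidenedecahydroazulen-5-yl]hex-5-en-3-yl acetate
Conditions: SeO2 (0.5 equiv), t-BuOOH (5 equiv), CH2Cl2, 0 → 23 °C
Reagents that add atoms: selenium dioxide, O=[Se]=O; tert-butyl hydroperoxide, CC(C)(C)OO
Why: Sharpless SeO2/t-BuOOH allylic hydroxylation (ene reaction then [2,3]-sigmatropic shift) oxidises each exocyclic methylene at its ring CH2 in preference to the allylic methines and the slow monosubstituted allyl group, oxygen being delivered to the face anti to the substituent on the adjacent ring-fusion carbon (3R and 9S).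

Step 14
Reactants: 24 (2S,3S)-2-[(2R,3aR,4S,5R,7S,8aS)-2,4,7-trihydroxy-3,8-dimethylidenedecahydroazulen-5-yl]hex-5-en-3-yl acetate
Product: 25 (2S,3S)-2-[(2R,3aR,4S,5R,7S,8aS)-2,4,7-trihydroxy-3,8-dimethylidenedecahydroazulen-5-yl]-6-methylhept-5-en-3-yl acetate (target, CNP0210891.2)
Conditions: 2-methylbut-2-ene (excess), second-generation Grubbs catalyst RuCl2(=CHPh)(H2IMes)(PCy3) (5 mol%), CH2Cl2, 40 °C
Reagents that add atoms: 2-methylbut-2-ene, CC=C(C)C
Why: Olefin cross-metathesis with 2-methylbut-2-ene exchanges the terminal CH2 of the monosubstituted allyl group for an isopropylidene unit while the 1,1-disubstituted exocyclic alkenes do not react.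

## Compound list

1 | geranyl acetate, (2E)-3,7-dimethylocta-2,6-dien-1-yl acetate | CC(=O)OC/C=C(\C)CCC=C(C)C | starting material
2 | ozonide of 1 at the 6,7-alkene, (2E)-5-(5,5-dimethyl-1,2,4-trioxolan-3-yl)-3-methylpent-2-en-1-yl acetate (not isolated) | CC(=O)OC/C=C(\C)CCC1OOC(C)(C)O1 | intermediate
3 | (2E)-3-methyl-6-oxohex-2-en-1-yl acetate | CC(=O)OC/C=C(\C)CCC=O | intermediate
4 | (2E)-3-methylhept-2-en-6-yn-1-yl acetate (not isolated) | CC(=O)OC/C=C(\C)CCC#C | intermediate
5 | (2E)-3-methylhept-2-en-6-yn-1-ol | OC/C=C(\C)CCC#C | intermediate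
6 | (2E)-1-bromo-3-methylhept-2-en-6-yne | BrC/C=C(\C)CCC#C | intermediate
7 | 2-methylprop-2-en-1-ol (methallyl alcohol) | C=C(C)CO | starting material
8 | C,O-dilithio dianion of 7, lithium 2-(lithiomethyl)prop-2-en-1-olate (not isolated) | [Li+].[Li+].[CH2-]C(=C)C[O-] | intermediate
9 | (5E)-6-methyl-2-methylidenedec-5-en-9-yn-1-ol | OCC(=C)CC/C=C(\C)CCC#C | intermediate
10 | dilithium alkoxide acetylide of 9 (not isolated) | [Li+].[Li+].[O-]CC(=C)CC/C=C(\C)CCC#[C-] | intermediate
11 | (6E)-11-hydroxy-6-methyl-10-methylideneundec-6-en-2-ynal | OCC(=C)CC/C=C(\C)CCC#CC=O | intermediate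
12 | O4-bis(isopinocampheyl)boryl ether of 13 (borinate, not isolated) | OCC(=C)CC/C=C(\C)CCC#C[C@H](CC=C)OB([C@@H]1C[C@@H]2C[C@H]([C@H]1C)C2(C)C)[C@@H]1C[C@@H]2C[C@H]([C@H]1C)C2(C)C | intermediate
13 | (4S,9E)-9-methyl-13-methylidenetetradeca-1,9-dien-5-yne-4,14-diol | OCC(=C)CC/C=C(\C)CCC#C[C@H](CC=C)O | intermediate
14 | cyclic alkenylmagnesium alkoxide from 13: methyl on C11, magnesium bridging C7 and O12, remote bromomagnesium alkoxide (not isolated) | Br[Mg]OCC(=C)CC/C=C(\C)CCC1=C(C)[C@H](CC=C)O[Mg]1 | intermediate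
15 | (2Z,4S)-4-hydroxy-2-[(3E)-8-hydroxy-3-methyl-7-methylideneoct-3-en-1-yl]-3-methylhepta-2,6-dienoic acid (not isolated) | OCC(=C)CC/C=C(\C)CC/C(C(O)=O)=C(\C)[C@H](CC=C)O | intermediate
16 | (5S)-3-[(3E)-8-hydroxy-3-methyl-7-methylideneoct-3-en-1-yl]-4-methyl-5-(prop-2-en-1-yl)furan-2(5H)-one | OCC(=C)CC/C=C(\C)CCC1=C(C)[C@H](CC=C)OC1=O | intermediate
17 | (3R,4S,5S)-3-[(3E)-8-hydroxy-3-methyl-7-methylideneoct-3-en-1-yl]-4-methyl-5-(prop-2-en-1-yl)oxolan-2-one (all-cis lactone) | OCC(=C)CC/C=C(\C)CC[C@@H]1[C@H](C)[C@H](CC=C)OC1=O | intermediate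
18 | (3R,4S,5S)-3-[(3E)-7-(bromomethyl)-3-methylocta-3,7-dien-1-yl]-4-methyl-5-(prop-2-en-1-yl)oxolan-2-one | BrCC(=C)CC/C=C(\C)CC[C@@H]1[C@H](C)[C@H](CC=C)OC1=O | intermediate
19 | (3R,4S,5S)-3-[(3E)-7-(bromomethyl)-3-methylocta-3,7-dien-1-yl]-4-methyl-5-(prop-2-en-1-yl)oxolan-2-ol (anomer mixture) | BrCC(=C)CC/C=C(\C)CC[C@@H]1[C@H](C)[C@H](CC=C)OC1O | intermediate
20 | S-allyl thiolanium bromide of 19, bromide replaced by tetrahydrothiophenium (not isolated) | C1CC[S+](C1)CC(=C)CC/C=C(\C)CC[C@@H]2[C@H](C)[C@H](CC=C)OC2O.[Br-] | intermediate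
21 | lithium C12-alkoxide of the macrocyclic vinyl epoxide, the deacetyl form of 22 (not isolated) | C=C1CC/C=C(\C)CC[C@H]([C@H](C)[C@H](CC=C)[O-])[C@@H]2O[C@@H]12.[Li+] | intermediate
22 | (2S,3S)-2-[(1S,2R,5E,10S)-5-methyl-9-methylidene-11-oxabicyclo[8.1.0]undec-5-en-2-yl]hex-5-en-3-yl acetate (ten-membered 1(10)E-ene, 4(19)-ene, 5S,6S-trans-epoxide) | C=C1CC/C=C(\C)CC[C@H]([C@H](C)[C@H](CC=C)OC(C)=O)[C@@H]2O[C@@H]12 | intermediate
23 | (2S,3S)-2-[(3aR,4S,5R,8aS)-4-hydroxy-3,8-dimethylidenedecahydroazulen-5-yl]hex-5-en-3-yl acetate (trans-fused) | C=C1[C@@H]2[C@@H](O)[C@@H]([C@H](C)[C@H](CC=C)OC(C)=O)CCC(=C)[C@H]2CC1 | intermediate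
24 | (2S,3S)-2-[(2R,3aR,4S,5R,7S,8aS)-2,4,7-trihydroxy-3,8-dimethylidenedecahydroazulen-5-yl]hex-5-en-3-yl acetate | C=C1[C@@H]2[C@@H](O)[C@@H]([C@H](C)[C@H](CC=C)OC(C)=O)C[C@H](O)C(=C)[C@H]2C[C@H]1O | intermediate
25 | (2S,3S)-2-[(2R,3aR,4S,5R,7S,8aS)-2,4,7-trihydroxy-3,8-dimethylidenedecahydroazulen-5-yl]-6-methylhept-5-en-3-yl acetate (CNP0210891.2) | C=C1[C@@H]2[C@@H](O)[C@@H]([C@H](C)[C@H](CC=C(C)C)OC(C)=O)C[C@H](O)C(=C)[C@H]2C[C@H]1O | target

## Step count and risks

Total step count: 14. Longest linear sequence: 14 steps, from geranyl acetate 1.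

**Risk 1, step 11.** The macrocyclising ylide epoxidation has no direct precedent. The ten-membered ring may not close, and the freed C12 alkoxide may open the new epoxide to a tetrahydrofuran before it is acetylated. The fallback uses an allyl sulfone at C5 as both nucleophile and leaving group, and sets out from 18. PhSO2Na in DMF gives the sulfonyl lactone F1. i-Bu2AlH gives the sulfonyl lactol F2. LiN(SiMe3)2 at high dilution closes the ring by Julia-type addition of the sulfonyl carbanion to the aldehyde tautomer, giving the macrocyclic hydroxy sulfone F3 (no epoxide, so no ether formation). Acetylation of the less hindered C12 hydroxyl gives the monoacetate F4. EtAlCl2 then ionises the allylic sulfone (Trost-type) and the same transannular C1–C5 closure delivers 23, where the fallback rejoins the route.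

**Risk 2, step 12.** The transannular cyclisation may give the cis-fused C1 epimer, or endocyclic alkene isomers by loss of H1 or H9 instead of H18. The fallback sets out from 22. Thiyl-radical E→Z isomerisation (PhSSPh, hν) gives the (1Z)-macrocycle F5. In F5 the hydrogen and C2 on C1 are exchanged relative to 22, so the same fold creates the opposite configuration at C1. Cyclisation of F5 under the step 12 conditions returns to 23.

**Risk 3, step 13.** The double allylic hydroxylation may give the wrong carbinol configuration at C3 (the less certain site) or at C9, or over-oxidise. The fallback sets out from 23 and fixes configuration by oxidation, reduction and inversion. SeO2/t-BuOOH followed by MnO2 gives the bis-enone F6 regardless of carbinol configuration. NaBH4/CeCl3·7H2O reduces both ketones from their open faces; this is expected to give the 3,9-diepimer F7. Mitsunobu inversion (4-nitrobenzoic acid, PPh3, diisopropyl azodicarboxylate) gives the bis(4-nitrobenzoate) F8 with the natural 3R,9S configuration. K2CO3/MeOH at 0 °C removes the activated esters in preference to the hindered C12 acetate and returns 24. If the Luche step already gives the natural carbinols, the last two operations are omitted.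

## Further compounds

F1 | step 11 | (3R,4S,5S)-4-methyl-3-{(3E)-3-methyl-7-[(phenylsulfonyl)methyl]octa-3,7-dien-1-yl}-5-(prop-2-en-1-yl)oxolan-2-one | O=S(=O)(CC(=C)CC/C=C(\C)CC[C@@H]1[C@H](C)[C@H](CC=C)OC1=O)c2ccccc2
F2 | step 11 | (3R,4S,5S)-4-methyl-3-{(3E)-3-methyl-7-[(phenylsulfonyl)methyl]octa-3,7-dien-1-yl}-5-(prop-2-en-1-yl)oxolan-2-ol (anomer mixture) | O=S(=O)(CC(=C)CC/C=C(\C)CC[C@@H]1[C@H](C)[C@H](CC=C)OC1O)c2ccccc2
F3 | step 11 | ten-membered hydroxy sulfone: 1(10)E-ene, 4(19)-methylidene, 5-phenylsulfonyl (C5 epimers), 6S-hydroxy, 7R side chain (11S,12S)-12-hydroxy with allyl terminus | C=C1CC/C=C(\C)CC[C@H]([C@H](C)[C@H](CC=C)O)[C@H](O)C1S(=O)(=O)c2ccccc2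
F4 | step 11 | 12-O-acetate of F3 | C=C1CC/C=C(\C)CC[C@H]([C@H](C)[C@H](CC=C)OC(C)=O)[C@H](O)C1S(=O)(=O)c2ccccc2
F5 | step 12 | (2S,3S)-2-[(1S,2R,5Z,10S)-5-methyl-9-methylidene-11-oxabicyclo[8.1.0]undec-5-en-2-yl]hex-5-en-3-yl acetate, the (1Z)-isomer of 22 | C=C1CC/C=C(/C)CC[C@H]([C@H](C)[C@H](CC=C)OC(C)=O)[C@@H]2O[C@@H]12
F6 | step 13 | 3,9-dioxo analogue of 24, (2S,3S)-2-[(3aR,4S,5R,8aS)-4-hydroxy-3,8-dimethylidene-2,7-dioxodecahydroazulen-5-yl]hex-5-en-3-yl acetate | C=C1[C@@H]2[C@@H](O)[C@@H]([C@H](C)[C@H](CC=C)OC(C)=O)CC(=O)C(=C)[C@H]2CC1=O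
F7 | step 13 | 3,9-diepimer of 24 (3S,9R carbinols) | C=C1[C@@H]2[C@@H](O)[C@@H]([C@H](C)[C@H](CC=C)OC(C)=O)C[C@@H](O)C(=C)[C@H]2C[C@@H]1O
F8 | step 13 | 3,9-bis(4-nitrobenzoate) of 24 (3R,9S) | C=C1[C@@H]2[C@@H](O)[C@@H]([C@H](C)[C@H](CC=C)OC(C)=O)C[C@H](OC(=O)c3ccc(cc3)[N+]([O-])=O)C(=C)[C@H]2C[C@H]1OC(=O)c4ccc(cc4)[N+]([O-])=O
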